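**Retrosynthetic overview**

- The strategy rests on lactone ring B (C1, O2, C3, C4, C4a, C8a). Its carbon frame is that of a homophthalate fused to benzene ring A. Its single stereocentre C3 lies between O2 and the enolisable benzylic C4, at the oxidation level of an aldehyde carbon.
- Cutting C3–C4 (aldol) and C1–O2 (acyl transfer) together gives 6,8-bis(benzyloxy)isochromane-1,3-dione and (7S)-7-(benzyloxy)dodecanal. The carboxyl group this leaves on C4 is removed afterwards by radical decarboxylation.
- Aldehyde: the C6′ carbinol comes from resolved (S)-1,2-epoxyheptane, the chain from a copper-catalysed opening with hex-5-enylmagnesium bromide, and the CHO from ozonolysis. Anhydride: ring A is bought as an arylacetate and C1 is added by formylation and oxidation.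
- Ring order: ring A is purchased, the anhydride ring is temporary, and ring B closes in step 10. All three hydroxyls travel as benzyl ethers, because a closing Lewis-acid ether cleavage would endanger the free C6′ carbinol. One hydrogenolysis therefore ends the route.

Key step: step 10

Assumption: the quinidine-derived squaramide is taken to give 3R with an alkyl aldehyde (for the same spatial result the CIP label at C3 is opposite to that of 3-aryl products); a first run is checked by circular dichroism of the derived dihydroisocoumarin, and if the sense is opposite the quinine-derived (8α,9S) pseudo-enantiomer is used with no other change.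

**Route**

Step 1
Reactants: 1 rac-1,2-epoxyheptane
Product: 2 (S)-1,2-epoxyheptane
Conditions: (S,S)-N,N′-bis(3,5-di-tert-butylsalicylidene)-1,2-cyclohexanediaminocobalt acetate (trivalent cobalt, 0.5 mol %), H2O (0.55 equiv), neat, 0 °C → rt; distil
Reagents that add atoms: none
Why: In this Jacobsen hydrolytic kinetic resolution the (S,S)-complex hydrates the (R)-epoxide much faster, so the unreacted (S)-epoxide, which carries the future C6′ configuration, is distilled away from the diol.

Step 2
Reactants: 3 6-bromohex-1-ene; 2 (S)-1,2-epoxyheptane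
Product: 5 (6S)-tridec-12-en-6-ol, via hex-5-enylmagnesium bromide 4 (not isolated)
Conditions: 3, Mg, THF, rt → 40 °C; then CuI (10 mol %), 2, THF, −30 → 0 °C; aq NH4Cl
Reagents that add atoms: none
Why: The copper-catalysed Grignard opening of a terminal epoxide is an SN2 attack at the unsubstituted carbon, so the C–O bond at the stereocentre is untouched and the S configuration passes into the carbinol.

Step 3
Reactants: 5 (6S)-tridec-12-en-6-ol
Product: 6 benzyl (6S)-tridec-12-en-6-yl ether
Conditions: NaH, BnBr, Bu4NI (cat.), THF/DMF, 0 °C → rt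
Reagents that add atoms: benzyl bromide, BrCc1ccccc1
Why: This Williamson etherification takes place at oxygen only, so the stereocentre is not involved, and the benzyl ether tolerates every step up to the final hydrogenolysis.

Step 4
Reactants: 6 benzyl (6S)-tridec-12-en-6-yl ether
Product: 8 (7S)-7-(benzyloxy)dodecanal, via secondary ozonide 7 (not isolated)
Conditions: O3, CH2Cl2, −78 °C (Sudan Red 7B end point); then PPh3, −78 °C → rt
Reagents that add atoms: ozone, [O-][O+]=O
Why: Ozonolysis (Criegee mechanism) of the only C=C bond with reductive work-up stops at the aldehyde, and the benzyl ether reacts with ozone far more slowly than a terminal alkene at −78 °C.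

Step 5
Reactants: 9 methyl 2-(3,5-dihydroxyphenyl)acetate
Product: 10 methyl 2-[3,5-bis(benzyloxy)phenyl]acetate
Conditions: BnBr (2.3 equiv), K2CO3, acetone, reflux
Reagents that add atoms: benzyl bromide, BrCc1ccccc1
Why: This Williamson etherification of both phenols uses a weak base that leaves the methyl ester and its α-CH2 alone.

Step 6
Reactants: 10 methyl 2-[3,5-bis(benzyloxy)phenyl]acetate
Product: 12 methyl 2-[3,5-bis(benzyloxy)-2-formylphenyl]acetate, via aryl iminium chloride 11 (not isolated)
Conditions: POCl3 (1.5 equiv), DMF, 0 → 60 °C; then ice–water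
Reagents that add atoms: N,N-dimethylformamide, CN(C)C=O; water, O
Why: The Vilsmeier–Haack formylation is an electrophilic aromatic substitution that goes to the position para to one benzyloxy group and ortho to the other rather than to the crowded site between both ethers, and the side-chain acid is kept as its ester because a free carboxyl would be consumed by POCl3.

Step 7
Reactants: 12 methyl 2-[3,5-bis(benzyloxy)-2-formylphenyl]acetate
Product: 13 2,4-bis(benzyloxy)-6-(2-methoxy-2-oxoethyl)benzoic acid
Conditions: NaClO2, NaH2PO4, 2-methylbut-2-ene (excess), t-BuOH/THF/H2O, rt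
Reagents that add atoms: sodium chlorite, [Na+].[O-]Cl=O
Why: The Pinnick oxidation converts the hindered aryl aldehyde into the acid without touching the benzyl ethers or the ester, and the alkene scavenger protects electron-rich ring A from chlorination.

Step 8
Reactants: 13 2,4-bis(benzyloxy)-6-(2-methoxy-2-oxoethyl)benzoic acid
Product: 14 2,4-bis(benzyloxy)-6-(carboxymethyl)benzoic acid
Conditions: LiOH (3 equiv), THF/MeOH/H2O, rt; then 1 M HCl
Reagents that add atoms: lithium hydroxide, [Li+].[OH-]
Why: Saponification (acyl–oxygen cleavage) of the unhindered aliphatic methyl ester followed by acidification gives the homophthalic diacid.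

Step 9
Reactants: 14 2,4-bis(benzyloxy)-6-(carboxymethyl)benzoic acid
Product: 15 6,8-bis(benzyloxy)isochromane-1,3-dione
Conditions: Ac2O (3 equiv), toluene, 110 °C; evaporate, triturate with dry Et2O
Reagents that add atoms: none
Why: Cyclodehydration of a homophthalic acid with acetic anhydride gives the six-membered cyclic anhydride, a standard transformation for alkoxy-substituted members of this class.

Step 10
Reactants: 15 6,8-bis(benzyloxy)isochromane-1,3-dione; 8 (7S)-7-(benzyloxy)dodecanal
Product: 18 (3R,4S)-6,8-bis(benzyloxy)-3-[(6S)-6-(benzyloxy)undecyl]-1-oxoisochromane-4-carboxylic acid, via anhydride enol 16 (not isolated), via aldol adduct 17 (not isolated)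
Conditions: 8 (1.2 equiv), 3-{[3,5-bis(trifluoromethyl)phenyl]amino}-4-{[(9R)-6′-methoxycinchonan-9-yl]amino}cyclobut-3-ene-1,2-dione (10 mol %), MTBE, −15 °C; dilute HCl wash; SiO2 (AcOH-doped eluent)
Reagents that add atoms: none
Why: The quinuclidine nitrogen of the catalyst deprotonates C4 of 15 to the enol(ate) 16, which stays hydrogen-bonded to the protonated catalyst while its remaining N–H donors bind the carbonyl oxygen of 8; C4 then adds to the aldehyde carbon (C3–C4, aldol adduct 17) and the new alkoxide acylates itself at C1 (C1–O2), which opens the anhydride and leaves the carboxyl group on C4. The closest known reaction type is the catalytic asymmetric formal [4+2] cycloaddition (aldol–lactonisation) of homophthalic anhydrides with aromatic and aliphatic aldehydes under cinchona squaramide catalysis, the oxygen counterpart of the Castagnoli–Cushman reaction. Ring B closes by 6-exo-trig addition–elimination at the aryl-bound carbonyl C1, whereas attack at the other anhydride carbonyl would be a 4-exo-trig closure to a strained β-lactone, so ring size fixes the regiochemistry. C3 is controlled by the catalyst, which presents one aldehyde face to the bound enolate, the C6′ ether being six bonds away and without bias; C4 is set relative to C3 (alkyl and carboxyl trans) in the same aldol transition state and is deleted in step 12. The step needs enantiofacial selectivity on an unbranched alkanal and chemoselectivity over self-condensation of 15 and self-aldol of 8, the latter being secured by the far higher C–H acidity of 15, the weak base, the low temperature and the small excess of 8. Only the chromatographically separated trans acid is carried on, so that the C3 purity is not diluted by the cis isomer.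

Step 11
Reactants: 18 (3R,4S)-6,8-bis(benzyloxy)-3-[(6S)-6-(benzyloxy)undecyl]-1-oxoisochromane-4-carboxylic acid
Product: 19 2-thioxopyridin-1(2H)-yl (3R,4S)-6,8-bis(benzyloxy)-3-[(6S)-6-(benzyloxy)undecyl]-1-oxoisochromane-4-carboxylate (Barton ester)
Conditions: 1-hydroxypyridine-2(1H)-thione, DCC, CH2Cl2, 0 °C, dark; filter, concentrate, use crude
Reagents that add atoms: 1-hydroxypyridine-2(1H)-thione, On1ccccc1=S
Why: Base-free carbodiimide O-acylation of the thiohydroxamic acid gives the Barton ester, and the absence of an amine base avoids β-elimination of the C3 acyloxy group from the now more acidic C4–H, so C3 is untouched.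

Step 12
Reactants: 19 Barton ester
Product: 20 (3R)-6,8-bis(benzyloxy)-3-[(6S)-6-(benzyloxy)undecyl]isochroman-1-one
Conditions: t-BuSH (15 equiv), toluene, tungsten lamp (250 W), 10–20 °C; SiO2
Reagents that add atoms: none
Why: In this Barton reductive decarboxylation visible light cleaves the N–O bond, CO2 is lost and the benzylic C4 radical takes hydrogen from the thiol in a radical chain, which erases the C4 stereocentre while C3, whose β-acyloxy bond does not fragment at this temperature, stays intact.

Step 13
Reactants: 20 (3R)-6,8-bis(benzyloxy)-3-[(6S)-6-(benzyloxy)undecyl]isochroman-1-one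
Product: 21 (3R)-6,8-dihydroxy-3-[(6S)-6-hydroxyundecyl]isochroman-1-one (CNP0198395.1)
Conditions: H2 (1 atm), 10% Pd/C, EtOAc/EtOH, rt
Reagents that add atoms: none
Why: Catalytic hydrogenolysis removes the two aryl benzyl ethers and the alkyl benzyl ether under neutral conditions, and the homobenzylic lactone C3–O2 bond is not cleaved, so both stereocentres survive.

**Compound list**

1 | rac-1,2-epoxyheptane | CCCCCC1CO1 | starting material
2 | (S)-1,2-epoxyheptane | CCCCC[C@H]1CO1 | intermediate
3 | 6-bromohex-1-ene | C=CCCCCBr | starting material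
4 | hex-5-enylmagnesium bromide | C=CCCCC[Mg]Br | intermediate
5 | (6S)-tridec-12-en-6-ol | CCCCC[C@H](O)CCCCCC=C | intermediate
6 | benzyl (6S)-tridec-12-en-6-yl ether | CCCCC[C@H](OCc1ccccc1)CCCCCC=C | intermediate
7 | 3-[(6S)-6-(benzyloxy)undecyl]-1,2,4-trioxolane (both epimers at the ring carbon) | CCCCC[C@H](OCc1ccccc1)CCCCCC1OCOO1 | intermediate
8 | (7S)-7-(benzyloxy)dodecanal | CCCCC[C@H](OCc1ccccc1)CCCCCC=O | intermediate
9 | methyl 2-(3,5-dihydroxyphenyl)acetate | COC(=O)Cc1cc(O)cc(O)c1 | starting material
10 | methyl 2-[3,5-bis(benzyloxy)phenyl]acetate | COC(=O)Cc1cc(OCc2ccccc2)cc(OCc2ccccc2)c1 | intermediate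
11 | [2,4-bis(benzyloxy)-6-(2-methoxy-2-oxoethyl)benzylidene]dimethylammonium chloride | COC(=O)Cc1cc(OCc2ccccc2)cc(OCc2ccccc2)c1C=[N+](C)C.[Cl-] | intermediate
12 | methyl 2-[3,5-bis(benzyloxy)-2-formylphenyl]acetate | COC(=O)Cc1cc(OCc2ccccc2)cc(OCc2ccccc2)c1C=O | intermediate
13 | 2,4-bis(benzyloxy)-6-(2-methoxy-2-oxoethyl)benzoic acid | COC(=O)Cc1cc(OCc2ccccc2)cc(OCc2ccccc2)c1C(=O)O | intermediate
14 | 2,4-bis(benzyloxy)-6-(carboxymethyl)benzoic acid | OC(=O)Cc1cc(OCc2ccccc2)cc(OCc2ccccc2)c1C(=O)O | intermediate
15 | 6,8-bis(benzyloxy)isochromane-1,3-dione | O=C1Cc2cc(OCc3ccccc3)cc(OCc3ccccc3)c2C(=O)O1 | intermediate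
16 | 6,8-bis(benzyloxy)-3-hydroxy-1H-isochromen-1-one | OC1=Cc2cc(OCc3ccccc3)cc(OCc3ccccc3)c2C(=O)O1 | intermediate
17 | (4S)-6,8-bis(benzyloxy)-4-[(1R,7S)-7-(benzyloxy)-1-hydroxydodecyl]isochromane-1,3-dione | CCCCC[C@H](OCc1ccccc1)CCCCC[C@@H](O)[C@H]1C(=O)OC(=O)c2c(OCc3ccccc3)cc(OCc3ccccc3)cc21 | intermediate
18 | (3R,4S)-6,8-bis(benzyloxy)-3-[(6S)-6-(benzyloxy)undecyl]-1-oxoisochromane-4-carboxylic acid | CCCCC[C@H](OCc1ccccc1)CCCCC[C@@H]1[C@@H](C(=O)O)c2cc(OCc3ccccc3)cc(OCc3ccccc3)c2C(=O)O1 | intermediate
19 | 2-thioxopyridin-1(2H)-yl (3R,4S)-6,8-bis(benzyloxy)-3-[(6S)-6-(benzyloxy)undecyl]-1-oxoisochromane-4-carboxylate | CCCCC[C@H](OCc1ccccc1)CCCCC[C@@H]1[C@@H](C(=O)On2ccccc2=S)c2cc(OCc3ccccc3)cc(OCc3ccccc3)c2C(=O)O1 | intermediate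
20 | (3R)-6,8-bis(benzyloxy)-3-[(6S)-6-(benzyloxy)undecyl]isochroman-1-one | CCCCC[C@H](OCc1ccccc1)CCCCC[C@@H]1Cc2cc(OCc3ccccc3)cc(OCc3ccccc3)c2C(=O)O1 | intermediate
21 | (3R)-6,8-dihydroxy-3-[(6S)-6-hydroxyundecyl]isochroman-1-one | CCCCC[C@H](O)CCCCC[C@@H]1Cc2cc(O)cc(O)c2C(=O)O1 | target

**Step count**

Total step count: 13.
Longest linear sequence: 9 steps (steps 5–13, from methyl 2-(3,5-dihydroxyphenyl)acetate).

**Steps most likely to fail**

Step 10.
- Facial discrimination of a flexible, unbranched alkanal may be weak.
- Acyl transfer to the electron-rich C1, which is flanked by an alkoxy group, may be slow enough for retro-aldol to erode selectivity.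
- Base-induced self-condensation of the anhydride may compete.

The fallback sets out from 6 and returns at 20, taking C3 from a resolved epoxide instead of an aldol. Alkene 6 is epoxidised with mCPBA to 2-[(6S)-6-(benzyloxy)undecyl]oxirane F1, formed as both epimers at the oxirane carbon. Hydrolytic kinetic resolution with the (R,R) enantiomer of the cobalt acetate complex of step 1 leaves (2R)-2-[(6S)-6-(benzyloxy)undecyl]oxirane F2. Purchased 1,3-bis(benzyloxy)-5-bromobenzene F3 is converted with Mg in THF into 3,5-bis(benzyloxy)phenylmagnesium bromide F4. Under CuI catalysis this opens F2 at its terminal carbon to give (2R,8S)-8-(benzyloxy)-1-[3,5-bis(benzyloxy)phenyl]tridecan-2-ol F5. NIS in MeCN iodinates the ring position ortho to the side chain and para to a benzyloxy group, giving (2R,8S)-8-(benzyloxy)-1-[3,5-bis(benzyloxy)-2-iodophenyl]tridecan-2-ol F6. Palladium-catalysed carbonylative lactonisation (Pd(OAc)2, PPh3, CO, K2CO3, DMF, 90 °C) then closes ring B and delivers 20.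

Step 12. Sulfur transfer from unreacted 19 to the stabilised benzylic C4 radical may outrun hydrogen transfer from the thiol and divert the chain.

The fallback sets out from 19 and returns at 20, and it makes the sulfur transfer the planned path. Compound 19 is photolysed without thiol to give (3R)-6,8-bis(benzyloxy)-3-[(6S)-6-(benzyloxy)undecyl]-4-(pyridin-2-ylsulfanyl)isochroman-1-one F7. The benzylic C–S bond of F7 is then cleaved reductively with Bu3SnH and AIBN in toluene at 90 °C to give 20.

Step 11. Once the carboxyl group is activated, β-elimination across C3–C4 may open ring B, or the carbodiimide adduct may undergo O→N acyl migration.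

The fallback sets out from 18 and returns at 20, with no pre-activation. The free acid undergoes direct photoredox hydrodecarboxylation by one-electron oxidation of its carboxylate. Conditions are 9-mesityl-10-methylacridinium tetrafluoroborate (5 mol %), diphenyl disulfide (10 mol %), 2,6-lutidine, 1,2-dichloroethane and blue LED. This path makes no new compound (F0).

**Further compounds**

F1 | step 10 | 2-[(6S)-6-(benzyloxy)undecyl]oxirane (both epimers at the oxirane carbon) | CCCCC[C@H](OCc1ccccc1)CCCCCC1CO1
F2 | step 10 | (2R)-2-[(6S)-6-(benzyloxy)undecyl]oxirane | CCCCC[C@H](OCc1ccccc1)CCCCC[C@@H]1CO1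
F3 | step 10 | 1,3-bis(benzyloxy)-5-bromobenzene (purchased) | Brc1cc(OCc2ccccc2)cc(OCc2ccccc2)c1
F4 | step 10 | 3,5-bis(benzyloxy)phenylmagnesium bromide | Br[Mg]c1cc(OCc2ccccc2)cc(OCc2ccccc2)c1
F5 | step 10 | (2R,8S)-8-(benzyloxy)-1-[3,5-bis(benzyloxy)phenyl]tridecan-2-ol | CCCCC[C@H](OCc1ccccc1)CCCCC[C@@H](O)Cc1cc(OCc2ccccc2)cc(OCc2ccccc2)c1
F6 | step 10 | (2R,8S)-8-(benzyloxy)-1-[3,5-bis(benzyloxy)-2-iodophenyl]tridecan-2-ol | CCCCC[C@H](OCc1ccccc1)CCCCC[C@@H](O)Cc1cc(OCc2ccccc2)cc(OCc2ccccc2)c1I
F7 | step 12 | (3R)-6,8-bis(benzyloxy)-3-[(6S)-6-(benzyloxy)undecyl]-4-(pyridin-2-ylsulfanyl)isochroman-1-one (both epimers at C4) | CCCCC[C@H](OCc1ccccc1)CCCCC[C@@H]1C(Sc2ccccn2)c2cc(OCc3ccccc3)cc(OCc3ccccc3)c2C(=O)O1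
F0 | step 11 | none | none
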